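## Retrosynthetic overview

1. Locants: decalin C1 (bears the side chain C1′–C5′, C5′ = CO2H), C2 (butenyl), C3(Me)=C4, C4a, C5, C6, C7 (O), C8 (Me), C8a. Enabling feature: the ring C1–C2–C3=C4–C4a–C8a is a cyclohexene (Diels–Alder retron) and its C1 carries the sp2 carbon C1′. After retro-[4+2] (C1–C2 and C4a–C8a), C1–C1′ is therefore the σ-bond between two alkenes of a 2,4,6-trienoate.
2. That bond is made by Stille coupling of an acyclic alkenylstannane (C1 to the butenyl terminus) with a 5-iodopentadienoate (C1′–C5′). The coupling turns an inert alkenyl metal into an activated 2π unit, and the hexaene cyclises in the same flask. Both rings and C1, C2, C4a and C8a arise together; no ring exists before this step.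
3. Stereochemical decoding: cis ring fusion, H-1 anti to H-8a, and butenyl syn to H-4a and cis to the chain correspond to E-C1=C8a, Z-C4=C4a, E-C2=C3 and an endo chain.
4. Stannane: tiglaldehyde → dienal → Z-Wittig → trienal. C7/C8 come from purchased (S)-but-3-yn-2-ol by anti-selective allenylzinc addition. This is the only bought stereocentre; the other five are relayed from it. Hydrostannation follows.
5. Endgame: desilylation, saponification, O-sulfation of C7–OH.

Key step: step 9

Assumption: the fully protonated form drawn (C7–OSO3H and CO2H) is taken as the target, so the last step ends with a cold H+ exchange; omitting it would give a salt form.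

## Route

Step 1
Reactants: 1 (E)-2-methylbut-2-enal (tiglaldehyde); 2 2-(triphenyl-λ5-phosphanylidene)propanal
Product: 3 (2E,4E)-2,4-dimethylhexa-2,4-dienal
Conditions: PhMe, 90 °C
Reagents that add atoms: none
Why: Wittig olefination with a stabilised, α-branched formyl ylide is E-selective and should stop after one homologation because 3 is more hindered and less electrophilic than 1; the E butenyl terminus is bought with 1.

Step 2
Reactants: 3 (2E,4E)-2,4-dimethylhexa-2,4-dienal; 4 (4-ethoxy-4-oxobutyl)triphenylphosphonium bromide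
Product: 6 ethyl (4Z,6E,8E)-6,8-dimethyldeca-4,6,8-trienoate, via phosphonium ylide 5 (not isolated)
Conditions: NaHMDS, THF, 0 °C; then 3, −78 °C → rt
Reagents that add atoms: none
Why: Lithium-free Wittig olefination of a non-stabilised ylide under kinetic control should give the Z-C4=C4a alkene without touching the two E alkenes of 3.

Step 3
Reactants: 6 ethyl (4Z,6E,8E)-6,8-dimethyldeca-4,6,8-trienoate
Product: 7 (4Z,6E,8E)-6,8-dimethyldeca-4,6,8-trienal
Conditions: DIBAL-H (1.05 equiv), CH2Cl2, −78 °C; cold aqueous quench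
Reagents that add atoms: none
Why: Partial ester reduction with one equivalent of DIBAL-H at −78 °C stops at the aldehyde level after a cold quench and leaves the triene, which is not conjugated to the carbonyl group, untouched.

Step 4
Reactants: 8 (S)-but-3-yn-2-ol
Product: 9 (S)-but-3-yn-2-yl methanesulfonate
Conditions: MsCl, Et3N, CH2Cl2, −78 → 0 °C
Reagents that add atoms: methanesulfonyl chloride CS(=O)(=O)Cl
Why: O-Sulfonylation does not touch the C–O bond, so the S configuration is retained.

Step 5
Reactants: 7 (4Z,6E,8E)-6,8-dimethyldeca-4,6,8-trienal; 9 (S)-but-3-yn-2-yl methanesulfonate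
Product: 11 (3R,4S,7Z,9E,11E)-3,9,11-trimethyltrideca-7,9,11-trien-1-yn-4-ol, via allenylzinc mesylate 10 (not isolated)
Conditions: Pd(OAc)2 (5 mol %), PPh3 (5 mol %), Et2Zn, THF, −78 → −20 °C; dil. HCl
Reagents that add atoms: none
Why: Marshall propargylation: Pd(0) displaces the mesylate anti (SN2′), Et2Zn transmetalates to the configurationally stable (M)-allenylzinc 10, and this adds to 7 through a cyclic syn-SE2′ transition state, so C8 (R) is set by chirality transfer with net inversion and C7 (S) by the anti arrangement that keeps the aldehyde chain away from the allenyl methyl group; any syn isomer is removed by chromatography.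

Step 6
Reactants: 11 (3R,4S,7Z,9E,11E)-3,9,11-trimethyltrideca-7,9,11-trien-1-yn-4-ol
Product: 12 tert-butyl(dimethyl){[(3R,4S,7Z,9E,11E)-3,9,11-trimethyltrideca-7,9,11-trien-1-yn-4-yl]oxy}silane
Conditions: TBSOTf, 2,6-lutidine, CH2Cl2, −78 °C
Reagents that add atoms: tert-butyldimethylsilyl triflate CC(C)(C)[Si](C)(C)OS(=O)(=O)C(F)(F)F
Why: Buffered silylation of a secondary alcohol with a silyl triflate installs the bulky C7 substituent that later steers the facial selectivity.

Step 7
Reactants: 12 tert-butyl(dimethyl){[(3R,4S,7Z,9E,11E)-3,9,11-trimethyltrideca-7,9,11-trien-1-yn-4-yl]oxy}silane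
Product: 13 tributyl{(1E,3R,4S,7Z,9E,11E)-4-[(tert-butyldimethylsilyl)oxy]-3,9,11-trimethyltrideca-1,7,9,11-tetraen-1-yl}stannane
Conditions: Bu3SnH (slow addition), PdCl2(PPh3)2 (2 mol %), THF, 0 °C
Reagents that add atoms: tributyltin hydride CCCC[SnH](CCCC)CCCC
Why: Pd-catalysed syn-hydrostannation of a terminal alkyne places tin on the terminal carbon because the propargylic carbon C8 is branched, which gives the E-alkenylstannane, and the internal, substituted alkenes of the triene react far more slowly than the alkyne.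

Step 8
Reactants: 14 ethyl (E)-4-oxobut-2-enoate
Product: 15 ethyl (2E,4E)-5-iodopenta-2,4-dienoate
Conditions: CrCl2, CHI3, THF, 0 °C, dark
Reagents that add atoms: iodoform IC(I)I
Why: Takai olefination: the gem-dichromium reagent adds chemoselectively to the aldehyde and eliminates to the E-iodoalkene, leaving the enoate intact.

Step 9
Reactants: 13 tributyl{(1E,3R,4S,7Z,9E,11E)-4-[(tert-butyldimethylsilyl)oxy]-3,9,11-trimethyltrideca-1,7,9,11-tetraen-1-yl}stannane; 15 ethyl (2E,4E)-5-iodopenta-2,4-dienoate
Product: 17 ethyl (2E,4E)-5-{(1S,2R,4aS,7S,8R,8aR)-2-[(2E)-but-2-en-2-yl]-7-[(tert-butyldimethylsilyl)oxy]-3,8-dimethyl-1,2,4a,5,6,7,8,8a-octahydronaphthalen-1-yl}penta-2,4-dienoate, via acyclic hexaenoate 16 (not isolated)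
Conditions: Pd2(dba)3 (2.5 mol %), AsPh3 (20 mol %), BHT, degassed PhMe–DMF (4:1, 0.01 M), dark, 45 °C; then 110 °C in the same flask
Reagents that add atoms: none
Why: Pd(0) inserts into the C–I bond of 15, transmetalates with 13 and reductively eliminates with retention at both alkenes, so C1–C1′ is made as an sp2–sp2 bond and the inert alkenyl-metal terminus becomes the ε,ζ-alkene of the all-E 2,4,6-trienoate 16, whose lowered LUMO then engages the electron-rich C2=C3–C4=C4a diene on heating in a concerted, asynchronous intramolecular [4+2] cycloaddition (C4a–C8a bond leading, ζ-acceptor matched with the donor terminus of the triene); the closest known reaction type is the domino Stille (or Suzuki) coupling/intramolecular or transannular Diels–Alder reaction of polyenoates. Both rings close in this one event: the cyclohexene C1–C2–C3=C4–C4a–C8a by [4+2] union through C1–C2 and C4a–C8a, and the cyclohexane C4a–C5–C6–C7–C8–C8a as the fused ring of a type-1 (terminally tethered, four-atom tether) cycloaddition through the same C4a–C8a bond. C1/C8a (H-1 anti to H-8a) follow from suprafacial addition to the E-C1=C8a alkene and C2/C4a (butenyl syn to H-4a) from the E-C2=C3/Z-C4=C4a geometry, and because the tether occupies the inside position of the Z alkene it can reach C8a only with C8 exo, which enforces the cis ring fusion and places the dienoate chain endo, that is, cis to the butenyl group. The absolute sense is relayed from C7/C8: in the chair-like tether C1 is axial on C8a, so attack on the diene face that would make the OTBS group axial suffers a 1,3-diaxial OTBS/C1 clash, and the reacting conformer has OTBS equatorial and the C8 methyl axial and anti to C1, which leads to the (1S,2R,4aS,8aR) array. The step also needs periselectivity (triene as 4π and C1=C8a as 2π, not the exchanged roles), and this is secured by the C3 methyl group, whose A(1,3) strain with C5 across the Z alkene drives the diene out of its s-trans form, whereas the all-E trienoate would have to leave its s-trans C1–C1′ conformation and bond at C4 next to fully substituted C3; ring size excludes the other chain alkenes as 2π partners. BHT, exclusion of light, high dilution and a temperature near 110 °C are chosen to hold back polyene isomerisation, intermolecular cycloaddition and the [1,5]-H shift open to Z dienes.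

Step 10
Reactants: 17 the silyl-protected decalin ethyl dienoate of step 9
Product: 18 ethyl (2E,4E)-5-{(1S,2R,4aS,7S,8R,8aR)-2-[(2E)-but-2-en-2-yl]-7-hydroxy-3,8-dimethyl-1,2,4a,5,6,7,8,8a-octahydronaphthalen-1-yl}penta-2,4-dienoate
Conditions: TBAF, THF, rt
Reagents that add atoms: none
Why: Fluoride-driven Si–O cleavage (silyl ether deprotection) leaves the ester, the alkenes and all stereocentres unaffected.

Step 11
Reactants: 18 the hydroxy ethyl ester of step 10
Product: 19 (2E,4E)-5-{(1S,2R,4aS,7S,8R,8aR)-2-[(2E)-but-2-en-2-yl]-7-hydroxy-3,8-dimethyl-1,2,4a,5,6,7,8,8a-octahydronaphthalen-1-yl}penta-2,4-dienoic acid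
Conditions: LiOH, THF–MeOH–H2O, rt; then 1 M HCl to pH 3
Reagents that add atoms: lithium hydroxide [Li+].[OH-]
Why: Saponification (BAc2) of the dienoate; hydroxide is not basic enough to remove the ε-hydrogen at C1, so C1 is not epimerised.

Step 12
Reactants: 19 the hydroxy dienoic acid of step 11
Product: 20 (2E,4E)-5-{(1S,2R,4aS,7S,8R,8aR)-2-[(2E)-but-2-en-2-yl]-3,8-dimethyl-7-(sulfooxy)-1,2,4a,5,6,7,8,8a-octahydronaphthalen-1-yl}penta-2,4-dienoic acid (target)
Conditions: SO3·pyridine, pyridine, 0 °C → rt; H2O; Dowex 50W (H+ form), 0 °C, lyophilisation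
Reagents that add atoms: sulfur trioxide–pyridine complex O=S(=O)([O-])[n+]1ccccc1
Why: O-Sulfation of a secondary alcohol with the mild SO3·pyridine complex takes place at oxygen with retention at C7, the carboxylic acid is recovered unchanged after the aqueous work-up, and cold H+ exchange delivers the fully protonated form.

## Compound list

1 | (E)-2-methylbut-2-enal (tiglaldehyde) | C/C=C(\C)C=O | starting material
2 | 2-(triphenyl-λ5-phosphanylidene)propanal | CC(C=O)=P(c1ccccc1)(c1ccccc1)c1ccccc1 | starting material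
3 | (2E,4E)-2,4-dimethylhexa-2,4-dienal | C/C=C(\C)/C=C(\C)C=O | intermediate
4 | (4-ethoxy-4-oxobutyl)triphenylphosphonium bromide | CCOC(=O)CCC[P+](c1ccccc1)(c1ccccc1)c1ccccc1.[Br-] | starting material
5 | ethyl 4-(triphenyl-λ5-phosphanylidene)butanoate (ylide, not isolated) | CCOC(=O)CCC=P(c1ccccc1)(c1ccccc1)c1ccccc1 | intermediate
6 | ethyl (4Z,6E,8E)-6,8-dimethyldeca-4,6,8-trienoate | C/C=C(\C)/C=C(\C)/C=C\CCC(=O)OCC | intermediate
7 | (4Z,6E,8E)-6,8-dimethyldeca-4,6,8-trienal | C/C=C(\C)/C=C(\C)/C=C\CCC=O | intermediate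
8 | (S)-but-3-yn-2-ol | C[C@H](O)C#C | starting material
9 | (S)-but-3-yn-2-yl methanesulfonate | C[C@H](OS(C)(=O)=O)C#C | intermediate
10 | (M)-buta-1,2-dien-1-ylzinc methanesulfonate (not isolated) | CC([H])=[C@]=C([H])[Zn]OS(C)(=O)=O | intermediate
11 | (3R,4S,7Z,9E,11E)-3,9,11-trimethyltrideca-7,9,11-trien-1-yn-4-ol | C/C=C(\C)/C=C(\C)/C=C\CC[C@H](O)[C@H](C)C#C | intermediate
12 | TBS ether of 11 | C/C=C(\C)/C=C(\C)/C=C\CC[C@H](O[Si](C)(C)C(C)(C)C)[C@H](C)C#C | intermediate
13 | (1E,3R,4S,7Z,9E,11E)-alkenyl tributylstannane | C/C=C(\C)/C=C(\C)/C=C\CC[C@H](O[Si](C)(C)C(C)(C)C)[C@H](C)/C=C/[Sn](CCCC)(CCCC)CCCC | intermediate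
14 | ethyl (E)-4-oxobut-2-enoate | CCOC(=O)/C=C/C=O | starting material
15 | ethyl (2E,4E)-5-iodopenta-2,4-dienoate | CCOC(=O)/C=C/C=C/I | intermediate
16 | ethyl (2E,4E,6E,8R,9S,12Z,14E,16E)-9-[(tert-butyldimethylsilyl)oxy]-8,14,16-trimethyloctadeca-2,4,6,12,14,16-hexaenoate (not isolated) | C/C=C(\C)/C=C(\C)/C=C\CC[C@H](O[Si](C)(C)C(C)(C)C)[C@H](C)/C=C/C=C/C=C/C(=O)OCC | intermediate
17 | cis-decalin ethyl dienoate, C7-OTBS, (1S,2R,4aS,7S,8R,8aR) | C/C=C(\C)[C@@H]1C(C)=C[C@H]2CC[C@H](O[Si](C)(C)C(C)(C)C)[C@H](C)[C@H]2[C@@H]1/C=C/C=C/C(=O)OCC | intermediate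
18 | cis-decalin ethyl dienoate, C7-OH | C/C=C(\C)[C@@H]1C(C)=C[C@H]2CC[C@H](O)[C@H](C)[C@H]2[C@@H]1/C=C/C=C/C(=O)OCC | intermediate
19 | cis-decalin dienoic acid, C7-OH | C/C=C(\C)[C@@H]1C(C)=C[C@H]2CC[C@H](O)[C@H](C)[C@H]2[C@@H]1/C=C/C=C/C(=O)O | intermediate
20 | CNP0450810.2, C7 hydrogen sulfate of 19 | C/C=C(\C)[C@@H]1C(C)=C[C@H]2CC[C@H](OS(=O)(=O)O)[C@H](C)[C@H]2[C@@H]1/C=C/C=C/C(=O)O | target

## Counts and risks

Total step count: 12. Longest linear sequence: 10 (steps 1, 2, 3, 5, 6, 7, 9, 10, 11, 12).

**Step 9.**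
- Risks: the two polyene halves may exchange their 4π and 2π roles. The facial bias from C7/C8 may be too small. The Z diene may isomerise or undergo a [1,5]-H shift before it cyclises.
- Fallback: it sets out from 13 and comes back at 17. Tin–lithium exchange (n-BuLi, THF, −78 °C) gives the alkenyllithium F1. Formylation with DMF gives the (E)-enal F2, which has a single, strongly activated 2π unit and no second diene. A Me2AlCl-promoted intramolecular Diels–Alder reaction (CH2Cl2, −78 → −20 °C), with the same Z-diene/endo logic but at low temperature, gives the decalin-1-carbaldehyde F3. Horner–Wadsworth–Emmons olefination with triethyl 4-phosphonocrotonate (LiHMDS, THF, −78 → 0 °C) then installs the E,E-dienoate and gives 17.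

**Step 2.**
- Risks: Z selectivity may erode with the conjugated, α-branched aldehyde, and the geometric isomers may be hard to separate.
- Fallback: it sets out from 3 and comes back at 7, and it fixes the Z geometry by syn reduction of an alkyne. Corey–Fuchs dibromoolefination (CBr4, PPh3, CH2Cl2, 0 °C) gives the dibromotriene F4. n-BuLi (2 equiv, THF, −78 °C) gives the lithium acetylide F5. Alkylation in the same flask with 2-(2-bromoethyl)-1,3-dioxolane (THF–DMPU) gives the dienyne acetal F6. Zn(Cu/Ag) semireduction in aqueous MeOH gives the Z-triene acetal F7. Mild hydrolysis (PPTS, wet acetone) gives 7.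

**Step 7.**
- Risks: regiocontrol may be incomplete (tin delivered to the internal carbon), or a palladium hydride may attack or isomerise the triene.
- Fallback: it sets out from 12 and comes back at 17. Syn-hydroboration with pinacolborane (cat. Cp2ZrHCl, Et3N, neat or CH2Cl2) places boron on the terminal carbon and gives the alkenylboronate F8. Suzuki coupling with 15 (Pd(PPh3)4, aq K3PO4, THF, rt) makes the same C1–C1′ bond and gives 16. After phase separation, 16 is heated in toluene with BHT to 17.

## Further compounds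

F1 | step 9 | alkenyllithium, {(1E,3R,4S,7Z,9E,11E)-4-[(tert-butyldimethylsilyl)oxy]-3,9,11-trimethyltrideca-1,7,9,11-tetraen-1-yl}lithium | C/C=C(\C)/C=C(\C)/C=C\CC[C@H](O[Si](C)(C)C(C)(C)C)[C@H](C)/C=C/[Li]
F2 | step 9 | (E)-enal, (2E,4R,5S,8Z,10E,12E)-5-[(tert-butyldimethylsilyl)oxy]-4,10,12-trimethyltetradeca-2,8,10,12-tetraenal | C/C=C(\C)/C=C(\C)/C=C\CC[C@H](O[Si](C)(C)C(C)(C)C)[C@H](C)/C=C/C=O
F3 | step 9 | decalin-1-carbaldehyde, (1S,2R,4aS,7S,8R,8aS)-2-[(2E)-but-2-en-2-yl]-7-[(tert-butyldimethylsilyl)oxy]-3,8-dimethyl-1,2,4a,5,6,7,8,8a-octahydronaphthalene-1-carbaldehyde | C/C=C(\C)[C@@H]1C(C)=C[C@H]2CC[C@H](O[Si](C)(C)C(C)(C)C)[C@H](C)[C@H]2[C@@H]1C=O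
F4 | step 2 | dibromotriene, (3E,5E)-1,1-dibromo-3,5-dimethylhepta-1,3,5-triene | C/C=C(\C)/C=C(\C)C=C(Br)Br
F5 | step 2 | lithium acetylide, [(3E,5E)-3,5-dimethylhepta-3,5-dien-1-yn-1-yl]lithium | C/C=C(\C)/C=C(\C)C#C[Li]
F6 | step 2 | dienyne acetal, 2-[(5E,7E)-5,7-dimethylnona-5,7-dien-3-yn-1-yl]-1,3-dioxolane | C/C=C(\C)/C=C(\C)C#CCCC1OCCO1
F7 | step 2 | Z-triene acetal, 2-[(3Z,5E,7E)-5,7-dimethylnona-3,5,7-trien-1-yl]-1,3-dioxolane | C/C=C(\C)/C=C(\C)/C=C\CCC1OCCO1
F8 | step 7 | alkenylboronate, pinacol (1E,3R,4S,7Z,9E,11E)-4-[(tert-butyldimethylsilyl)oxy]-3,9,11-trimethyltrideca-1,7,9,11-tetraen-1-ylboronate | C/C=C(\C)/C=C(\C)/C=C\CC[C@H](O[Si](C)(C)C(C)(C)C)[C@H](C)/C=C/B1OC(C)(C)C(C)(C)O1
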